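(The runs stem from a simulated flask for substances that don't exist, noise included.)

Which ends with the longer chains, Tuesday's flask or Thursday's? Start the reckoning from the count of chains, and leave the bench with this note.

| flask | free monomer | initiator | remark | time |
|---|---|---|---|---|
| cedar | 0.90 M (fed, over 3.0 h) | 2 mM | run made earlier; the fed solution adds 0.50 times the starting volume |  |
| elm | 0.90 M (fed, over 3.0 h) | 8 mM | run made earlier; the fed solution adds 0.50 times the starting volume |  |
| Tuesday's | 0.90 M (fed, over 3.0 h) | 4.0 mM | the fed solution adds 0.50 times the starting volume | 50 h |
| Thursday's | 0.90 M (fed, over 2.0 h) | 4.0 mM | the fed solution adds 0.50 times the starting volume | 50 h |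

| cedar: time / h | cedar: monomer in chains / % | elm: time / h | elm: monomer in chains / % |
|---|---|---|---|
| 10.0 | 40.5 | 5.00 | 40.2 |
| 20.0 | 57.0 | 15.0 | 76.3 |
| 30.0 | 64.8 | 25.0 | 86.3 |
| 40.0 | 66.8 | 40.0 | 89.7 |

(readings scatter by 0.5 percentage points)

- which of the two ends with the longer chains by the average number of monomer units in a chain (living and dead chains, two that joined counted as one) ("neither" if they lie within 10%) (Tuesday's / Thursday's / neither)
- average number of monomer units in a chain (living and dead chains, two that joined counted as one) at the end, Tuesday's
- average number of monomer units in a chain (living and dead chains, two that joined counted as one) at the end, Thursday's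

- charges are per starting volume, the dose included; the dosed solution carries all of it
- the average divides the monomer in chains by the number of chains, living and dead together; two radicals that join make one chain
- reactions considered so far: free monomer + growing radical -> monomer in chains + growing radical; 2 growing radical -> dead chain; initiator -> 2 initiating radical; free monomer + initiating radical -> growing radical + monomer in chains
- the earlier runs do not show the number of chains; that part of a forecast is a guess

Divide the free monomer charge by the initiator charge: this gives 225 in Tuesday's and Thursday's alike, the units per initiator. Each initiator gives two initiating radicals, each starts a chain, and two that join make one chain. So at full efficiency, which the earlier runs cannot show, average length is the fraction in chains times this ratio.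

Now read that fraction. Take the logarithm of one over the fraction left at 40.0 h: the cedar reading gives 1.10 and the elm reading 2.27, a ratio of 2.06 for 4.00 times the initiator, so in these two readings this depth goes roughly as the square root of the charge. The initiator charge of Tuesday's and Thursday's lies at the geometric middle of the two, so taking that depth for the end, my estimate is 79.5% in chains and a length of 179.

Leave the feed alone: the ratio holds no dosing time, and both feeds end well before 50 h. Leave the initiator charge alone too: it stands in the ratio, so in this reckoning the length moves with it.

The forecast says neither, with 180 (160 to 340) for Tuesday's and 183 (162 to 345) for Thursday's, since “combination gives one chain per initiator”.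

The simulation gives 183 for Tuesday's and 185 for Thursday's: neither.

    free monomer + growing radical → monomer in chains + growing radical, rate k1*[growing radical]*[free monomer] (k = 4100 M⁻¹ s⁻¹)
    2 growing radical → dead chain (k = 1.40 × 10⁹ M⁻¹ s⁻¹)
    initiator → 2 initiating radical (k = 3.60 × 10⁻⁵ s⁻¹)
    free monomer + initiating radical → growing radical + monomer in chains (k = 89000 M⁻¹ s⁻¹)

Take the joining of growing radicals out of Thursday's and its length goes from 185 to 493. With that step in place, the ratio times Thursday's 82.0% in chains gives 185. Now take a neighbour of Tuesday's charged with 0.0024 M of initiator: its ratio is 375, and times its 72.3% in chains that gives 271. The simulation of that neighbour gives 272.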